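**Retrosynthetic overview**
1. Target 20 ⇐ acyclic tetraketone diol 18 by a one-pot aldol ring closure (C8→C3, cyclohexanone) followed by retro-Claisen acyl shift from C8 to O5; the ester is never made by a coupling reaction.
2. 18 ⇐ 15 (global oxidation, desilylation) ⇐ boron aldol of ethyl ketone 6 (C1–C8) with aldehyde 14 (C9–C15).
3. 6 ⇐ 3-pentanone + proline-derived propanal dimer (anti/Felkin boron aldol).
4. 14 ⇐ anti-crotylation of 11 ⇐ proline cross-aldol (dynamic kinetic resolution) of racemic pyranone aldehyde 9 ⇐ tetramethylpyranone 7 ⇐ 3-pentanone + acetic acid (triketone cyclodehydration).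
5. Ring order: γ-pyranone first (step 5), cyclohexanone last (step 14).

Assumption: the target is taken exactly as its SMILES defines it (nine stereocentres); locants C1–C15 in the text are those of acyclic precursor 18 (C1 = CH3 of the ethyl ketone, C14 carries the pyranone), and catalysts/stoichiometric reagents (prolines, c-Hex2BCl, crotyl-B(Ipc)2, IBX) are bought or freshly made and not counted as steps.

**Route**

Step 1
Reactants: 1 propanal (2 equiv)
Product: 2 (2S,3S)-3-hydroxy-2-methylpentanal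
Conditions: L-proline (10 mol %), DMF, 4 °C, slow addition
Reagents that add atoms: none
Why: Proline-catalysed direct aldehyde aldol (enamine, Houk–List transition state) gives the anti aldol with the α-methyl centre (future C4) set by the catalyst; the carbinol (future C3) is oxidised later, so its configuration does not matter.

Step 2
Reactants: 2 (2S,3S)-3-hydroxy-2-methylpentanal
Product: 3 (2S,3S)-2-methyl-3-(triethylsilyloxy)pentanal
Conditions: TESCl, imidazole, CH2Cl2, 0 °C
Reagents that add atoms: chlorotriethylsilane, CC[Si](Cl)(CC)CC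
Why: Silyl ether formation stops retro-aldol/dehydration and tags O3 with the labile group that is removed and oxidised in step 13; no stereocentre is touched.

Step 3
Reactants: 4 3-pentanone, 3 (2S,3S)-2-methyl-3-(triethylsilyloxy)pentanal
Product: 5 (4R,5R,6R,7S)-5-hydroxy-4,6-dimethyl-7-(triethylsilyloxy)nonan-3-one
Conditions: 4, c-Hex2BCl, Et3N, Et2O, 0 °C; then 3, −78 → −20 °C; H2O2, MeOH, pH 7 buffer
Reagents that add atoms: none
Why: Boron aldol via the (E)-enol dicyclohexylborinate (Zimmerman–Traxler chair) gives the 5,6-anti relationship, and Felkin–Anh attack on the α-methyl aldehyde (reinforced by the anti β-silyloxy group) gives 4,5-syn, so C5 and C6 are set in the matched sense.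

Step 4
Reactants: 5 (4R,5R,6R,7S)-5-hydroxy-4,6-dimethyl-7-(triethylsilyloxy)nonan-3-one
Product: 6 (4R,5R,6S,7S)-5-(tert-butyldimethylsilyloxy)-4,6-dimethyl-7-(triethylsilyloxy)nonan-3-one
Conditions: TBSOTf, 2,6-lutidine, CH2Cl2, −78 °C
Reagents that add atoms: tert-butyldimethylsilyl triflate, CC(C)(C)[Si](C)(C)OS(=O)(=O)C(F)(F)F
Why: Silylation of the β-hydroxy ketone at low temperature (no retro-aldol) puts the robust TBS group on O5, which must stay masked through the global oxidation; stereocentres unchanged (the descriptor at C6 of the name changes only through CIP priorities).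

Step 5
Reactants: 4 3-pentanone
Product: 7 2,3,5,6-tetramethyl-4H-pyran-4-one
Conditions: AcOH (2.5 equiv), polyphosphoric acid, 100 °C
Reagents that add atoms: acetic acid, CC(=O)O
Why: Acid-mediated double C-acylation of both α-carbons gives 3,5-dimethylheptane-2,4,6-trione, which cyclodehydrates to the γ-pyranone (the polyketide way of making this ring); no stereocentre.

Step 6
Reactants: 7 2,3,5,6-tetramethyl-4H-pyran-4-one
Product: 9 rac-2-(3,5,6-trimethyl-4-oxo-4H-pyran-2-yl)propanal, via lithium enolate of the formylated pyranone 8 (not isolated)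
Conditions: LDA (2.1 equiv), THF, −78 °C; HCO2Et; then MeI, DMPU, −78 → 0 °C; aq. NH4Cl
Reagents that add atoms: ethyl formate, CCOC=O; iodomethane, CI
Why: Vinylogous deprotonation of one of the two equivalent 2/6-methyl groups (the only acidic ones), Claisen formylation to the stabilised enolate 8 and C-methylation of that enolate give the α-branched aldehyde as a racemate, which is what step 7 needs.

Step 7
Reactants: 9 rac-2-(3,5,6-trimethyl-4-oxo-4H-pyran-2-yl)propanal, 1 propanal
Product: 10 (2R,3R,4R)-3-hydroxy-2-methyl-4-(3,5,6-trimethyl-4-oxo-4H-pyran-2-yl)pentanal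
Conditions: D-proline (20 mol %), DMF, 4 °C, propanal added by syringe pump
Reagents that add atoms: none
Why: Proposed new method: the D-proline enamine of propanal adds anti-selectively to 9, whose acidic C14–H racemises through its enol/enamine under the amine–acid conditions, so only the enantiomer offering its Felkin–Anh face reacts (dynamic kinetic resolution), which fixes C12 (catalyst), C13 (anti aldol) and C14 (13,14-syn, i.e. 12,14-anti methyls as in the target); closest known reactions are the proline-catalysed cross-aldol of aldehydes with α-branched acceptors and proline aldols of racemising α-branched aldehydes that proceed with dynamic kinetic resolution.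

Step 8
Reactants: 10 (2R,3R,4R)-3-hydroxy-2-methyl-4-(3,5,6-trimethyl-4-oxo-4H-pyran-2-yl)pentanal
Product: 11 (2R,3R,4R)-2-methyl-3-(triethylsilyloxy)-4-(3,5,6-trimethyl-4-oxo-4H-pyran-2-yl)pentanal
Conditions: TESOTf, 2,6-lutidine, CH2Cl2, −78 °C
Reagents that add atoms: triethylsilyl triflate, CC[Si](CC)(CC)OS(=O)(=O)C(F)(F)F
Why: Silylation of the hindered C13 hydroxyl with the same labile group as O3, so both are unmasked and oxidised together in step 13; the aldehyde α-centre is not epimerised at −78 °C with a hindered base.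

Step 9
Reactants: 11 (2R,3R,4R)-2-methyl-3-(triethylsilyloxy)-4-(3,5,6-trimethyl-4-oxo-4H-pyran-2-yl)pentanal
Product: 12 2-[(2R,3S,4S,5S,6S)-5-hydroxy-4,6-dimethyl-3-(triethylsilyloxy)oct-7-en-2-yl]-3,5,6-trimethyl-4H-pyran-4-one
Conditions: (E)-crotyl-B(Ipc)2 [Ipc from (+)-α-pinene, the antipode that adds to the Si face], THF/Et2O, −78 °C; then NaOH, H2O2
Reagents that add atoms: (E)-crotyldiisopinocampheylborane, C/C=C/CB([C@@H]1C[C@@H]2C[C@@H](C2(C)C)[C@H]1C)[C@@H]1C[C@@H]2C[C@@H](C2(C)C)[C@H]1C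
Why: Brown crotylboration through a closed chair transition state: the (E)-crotyl geometry gives the 10,11-anti relationship and the Ipc ligands impose Si-face (anti-Felkin, 11,12-anti) addition against the modest Felkin bias of the α-methyl aldehyde (mismatched case, reagent control), completing the anti,anti C10–C12 triad.

Step 10
Reactants: 12 2-[(2R,3S,4S,5S,6S)-5-hydroxy-4,6-dimethyl-3-(triethylsilyloxy)oct-7-en-2-yl]-3,5,6-trimethyl-4H-pyran-4-one
Product: 13 2-[(2R,3S,4S,5S,6S)-5-(tert-butyldimethylsilyloxy)-4,6-dimethyl-3-(triethylsilyloxy)oct-7-en-2-yl]-3,5,6-trimethyl-4H-pyran-4-one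
Conditions: TBSOTf, 2,6-lutidine, CH2Cl2, −78 → 0 °C
Reagents that add atoms: tert-butyldimethylsilyl triflate, CC(C)(C)[Si](C)(C)OS(=O)(=O)C(F)(F)F
Why: Silylation puts the robust TBS group on O11 (kept through the oxidation, like O5); no stereocentre is touched.

Step 11
Reactants: 13 2-[(2R,3S,4S,5S,6S)-5-(tert-butyldimethylsilyloxy)-4,6-dimethyl-3-(triethylsilyloxy)oct-7-en-2-yl]-3,5,6-trimethyl-4H-pyran-4-one
Product: 14 (2R,3R,4R,5S,6R)-3-(tert-butyldimethylsilyloxy)-2,4-dimethyl-5-(triethylsilyloxy)-6-(3,5,6-trimethyl-4-oxo-4H-pyran-2-yl)heptanal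
Conditions: OsO4 (2 mol %), NaIO4, 2,6-lutidine, dioxane/H2O, rt
Reagents that add atoms: sodium periodate (oxygen source via catalytic OsO4), [Na+].[O-]I(=O)(=O)=O
Why: Lemieux–Johnson oxidative cleavage takes only the terminal vinyl group (the pyranone C=C bonds are tetrasubstituted and electron-poor), and the lutidine buffer keeps the silyl ethers and the α-centre of the new aldehyde intact.

Step 12
Reactants: 6 (4R,5R,6S,7S)-5-(tert-butyldimethylsilyloxy)-4,6-dimethyl-7-(triethylsilyloxy)nonan-3-one, 14 (2R,3R,4R,5S,6R)-3-(tert-butyldimethylsilyloxy)-2,4-dimethyl-5-(triethylsilyloxy)-6-(3,5,6-trimethyl-4-oxo-4H-pyran-2-yl)heptanal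
Product: 15 (3S,4S,5R,6R,10S,11S,12S,13S,14R)-5,11-bis(tert-butyldimethylsilyloxy)-9-hydroxy-4,6,8,10,12-pentamethyl-3,13-bis(triethylsilyloxy)-14-(3,5,6-trimethyl-4-oxo-4H-pyran-2-yl)pentadecan-7-one (C8/C9 diastereomer mixture)
Conditions: 6, c-Hex2BCl, Et3N, Et2O, 0 °C; then 14, −78 → −20 °C; H2O2, MeOH, pH 7 buffer
Reagents that add atoms: none
Why: Boron aldol: the ketone is enolised only on its unbranched ethyl side (C8) and adds to the aldehyde under non-basic conditions; the new centres C8 and C9 need no control because C9 is oxidised and C8 becomes the enolisable β-diketone carbon.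

Step 13
Reactants: 15 aldol adduct (C8/C9 mixture)
Product: 17 (4R,5R,6R,10R,11R,12S,14S)-5,11-bis(tert-butyldimethylsilyloxy)-4,6,8,10,12-pentamethyl-14-(3,5,6-trimethyl-4-oxo-4H-pyran-2-yl)pentadecane-3,7,9,13-tetraone, via triol 16 (not isolated)
Conditions: IBX (excess), DMSO, rt
Reagents that add atoms: none
Why: IBX in DMSO cleaves triethylsilyl ethers while leaving TBS ethers, and oxidises the three freed or free secondary alcohols (C3, C9, C13) to ketones (IBX oxidation, clean for β-hydroxy ketone → β-diketone); near-neutral conditions are chosen so that C14, now α to a ketone, is not epimerised.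

Step 14
Reactants: 17 bis-TBS tetraketone
Product: 20 CNP0260549.2 (target), via tetraketone diol 18 (not isolated), via cyclohexanone ketol 19 (not isolated)
Conditions: HF·pyridine, pyridine, THF, 0 °C → rt; evaporate; neutral Al2O3, EtOAc, rt
Reagents that add atoms: none
Why: Proposed new method: fluoride frees O5 and O11, then on alumina the C7/C9 β-diketone adds through its doubly activated C8 to the C3 ketone (reversible 6-ring aldol; only C8 can react, which fixes which ketone ends up in the ring, and the ketol with equatorial ethyl gives 3R), after which the C5 hydroxyl, cis to the C9 acyl group on the now quaternary and non-enolisable C8, attacks C9 and retro-Claisen cleavage of C8–C9 gives the ester plus the C7 enolate, whose axial protonation gives the equatorial C8 methyl (8R) while C4, C5, C6 and the side-chain centres are untouched; closest known reactions are retro-Claisen acyl shifts of β-diketone hemiketals in related marine polypropionates and Robinson-type ketol cyclisations of 1,5-diketones.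

**Compound list**
1 | propanal | CCC=O | starting material
2 | (2S,3S)-3-hydroxy-2-methylpentanal | CC[C@H](O)[C@H](C)C=O | intermediate
3 | (2S,3S)-2-methyl-3-(triethylsilyloxy)pentanal | CC[C@H](O[Si](CC)(CC)CC)[C@H](C)C=O | intermediate
4 | 3-pentanone | CCC(=O)CC | starting material
5 | (4R,5R,6R,7S)-5-hydroxy-4,6-dimethyl-7-(triethylsilyloxy)nonan-3-one | CC[C@H](O[Si](CC)(CC)CC)[C@H](C)[C@@H](O)[C@@H](C)C(=O)CC | intermediate
6 | (4R,5R,6S,7S)-5-(tert-butyldimethylsilyloxy)-4,6-dimethyl-7-(triethylsilyloxy)nonan-3-one | CC[C@H](O[Si](CC)(CC)CC)[C@H](C)[C@@H](O[Si](C)(C)C(C)(C)C)[C@@H](C)C(=O)CC | intermediate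
7 | 2,3,5,6-tetramethyl-4H-pyran-4-one | Cc1oc(C)c(C)c(=O)c1C | intermediate
8 | lithium 2-(3,5,6-trimethyl-4-oxo-4H-pyran-2-yl)ethen-1-olate (enolate of the formylated pyranone) | [Li+].[O-]C=Cc1oc(C)c(C)c(=O)c1C | intermediate (not isolated)
9 | rac-2-(3,5,6-trimethyl-4-oxo-4H-pyran-2-yl)propanal | O=CC(C)c1oc(C)c(C)c(=O)c1C | intermediate
10 | (2R,3R,4R)-3-hydroxy-2-methyl-4-(3,5,6-trimethyl-4-oxo-4H-pyran-2-yl)pentanal | O=C[C@H](C)[C@H](O)[C@@H](C)c1oc(C)c(C)c(=O)c1C | intermediate
11 | (2R,3R,4R)-2-methyl-3-(triethylsilyloxy)-4-(3,5,6-trimethyl-4-oxo-4H-pyran-2-yl)pentanal | O=C[C@H](C)[C@H](O[Si](CC)(CC)CC)[C@@H](C)c1oc(C)c(C)c(=O)c1C | intermediate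
12 | 2-[(2R,3S,4S,5S,6S)-5-hydroxy-4,6-dimethyl-3-(triethylsilyloxy)oct-7-en-2-yl]-3,5,6-trimethyl-4H-pyran-4-one | C=C[C@H](C)[C@H](O)[C@H](C)[C@H](O[Si](CC)(CC)CC)[C@@H](C)c1oc(C)c(C)c(=O)c1C | intermediate
13 | 2-[(2R,3S,4S,5S,6S)-5-(tert-butyldimethylsilyloxy)-4,6-dimethyl-3-(triethylsilyloxy)oct-7-en-2-yl]-3,5,6-trimethyl-4H-pyran-4-one | C=C[C@H](C)[C@H](O[Si](C)(C)C(C)(C)C)[C@H](C)[C@H](O[Si](CC)(CC)CC)[C@@H](C)c1oc(C)c(C)c(=O)c1C | intermediate
14 | (2R,3R,4R,5S,6R)-3-(tert-butyldimethylsilyloxy)-2,4-dimethyl-5-(triethylsilyloxy)-6-(3,5,6-trimethyl-4-oxo-4H-pyran-2-yl)heptanal | O=C[C@H](C)[C@H](O[Si](C)(C)C(C)(C)C)[C@H](C)[C@H](O[Si](CC)(CC)CC)[C@@H](C)c1oc(C)c(C)c(=O)c1C | intermediate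
15 | (3S,4S,5R,6R,10S,11S,12S,13S,14R)-5,11-bis(tert-butyldimethylsilyloxy)-9-hydroxy-4,6,8,10,12-pentamethyl-3,13-bis(triethylsilyloxy)-14-(3,5,6-trimethyl-4-oxo-4H-pyran-2-yl)pentadecan-7-one, C8/C9 mixture | CC[C@H](O[Si](CC)(CC)CC)[C@H](C)[C@@H](O[Si](C)(C)C(C)(C)C)[C@@H](C)C(=O)C(C)C(O)[C@H](C)[C@H](O[Si](C)(C)C(C)(C)C)[C@H](C)[C@H](O[Si](CC)(CC)CC)[C@@H](C)c1oc(C)c(C)c(=O)c1C | intermediate
16 | (3S,4S,5R,6R,10S,11R,12R,13S,14R)-5,11-bis(tert-butyldimethylsilyloxy)-3,9,13-trihydroxy-4,6,8,10,12-pentamethyl-14-(3,5,6-trimethyl-4-oxo-4H-pyran-2-yl)pentadecan-7-one, C8/C9 mixture | CC[C@H](O)[C@H](C)[C@@H](O[Si](C)(C)C(C)(C)C)[C@@H](C)C(=O)C(C)C(O)[C@H](C)[C@H](O[Si](C)(C)C(C)(C)C)[C@H](C)[C@H](O)[C@@H](C)c1oc(C)c(C)c(=O)c1C | intermediate (not isolated)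
17 | (4R,5R,6R,10R,11R,12S,14S)-5,11-bis(tert-butyldimethylsilyloxy)-4,6,8,10,12-pentamethyl-14-(3,5,6-trimethyl-4-oxo-4H-pyran-2-yl)pentadecane-3,7,9,13-tetraone, C8 epimers/enol | CCC(=O)[C@H](C)[C@@H](O[Si](C)(C)C(C)(C)C)[C@@H](C)C(=O)C(C)C(=O)[C@H](C)[C@H](O[Si](C)(C)C(C)(C)C)[C@H](C)C(=O)[C@@H](C)c1oc(C)c(C)c(=O)c1C | intermediate
18 | (4R,5R,6R,10R,11R,12S,14S)-5,11-dihydroxy-4,6,8,10,12-pentamethyl-14-(3,5,6-trimethyl-4-oxo-4H-pyran-2-yl)pentadecane-3,7,9,13-tetraone, C8 epimers/enol | CCC(=O)[C@H](C)[C@@H](O)[C@@H](C)C(=O)C(C)C(=O)[C@H](C)[C@H](O)[C@H](C)C(=O)[C@@H](C)c1oc(C)c(C)c(=O)c1C | intermediate (not isolated)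
19 | (2S,3R,4R,5R,6R)-3-ethyl-3,5-dihydroxy-2,4,6-trimethyl-2-[(2R,3R,4S,6S)-3-hydroxy-2,4-dimethyl-5-oxo-6-(3,5,6-trimethyl-4-oxo-4H-pyran-2-yl)heptanoyl]cyclohexan-1-one | CC[C@@]1(O)[C@H](C)[C@@H](O)[C@@H](C)C(=O)[C@@]1(C)C(=O)[C@H](C)[C@H](O)[C@H](C)C(=O)[C@@H](C)c2oc(C)c(C)c(=O)c2C | intermediate (not isolated)
20 | (1R,2R,3R,4R,6R)-3-ethyl-3-hydroxy-2,4,6-trimethyl-5-oxocyclohexyl (2R,3R,4S,6S)-3-hydroxy-2,4-dimethyl-5-oxo-6-(3,5,6-trimethyl-4-oxo-4H-pyran-2-yl)heptanoate (CNP0260549.2) | CC[C@@]1(O)[C@H](C)[C@@H](OC(=O)[C@H](C)[C@H](O)[C@H](C)C(=O)[C@@H](C)c2oc(C)c(C)c(=O)c2C)[C@@H](C)C(=O)[C@@H]1C | target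

**Step count**
Total steps: 14. Longest linear sequence: 10 steps (4 → 7 → 9 → 10 → 11 → 12 → 13 → 14 → 15 → 17 → 20); the other branch (1 → 2 → 3 → 5 → 6) joins at step 12.

**Three steps most likely to fail, with fallbacks**

Step 7 (proline cross-aldol with dynamic kinetic resolution). The Felkin preference of 9 in the enamine aldol may be too low, or racemisation too slow, to give one C14 configuration. The fallback sets the C14 centre with an auxiliary instead and sets out from 7. Lithiated 7 is acylated with (S)-4-benzyl-2-oxooxazolidine-3-carbonyl chloride to give the N-acyl oxazolidinone F1. Its sodium enolate is methylated (NaHMDS, MeI, −78 °C) on the face away from the benzyl group to give the methylated imide F2. LiBH4 reduction releases the primary alcohol F3, and Dess–Martin oxidation gives the single-enantiomer aldehyde F4. F4 is used at once in the same D-proline aldol (shorter time, lower temperature, now an ordinary matched double stereodifferentiation) and the route is rejoined at 10.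

Step 9 (mismatched anti-crotylation). If reagent control does not override the Felkin bias of 11, the fallback changes the carbon nucleophile and sets out from 11. A chiral allenylzinc reagent is generated from the appropriate enantiomer of but-3-yn-2-yl mesylate (Pd(OAc)2, PPh3, Et2Zn, THF, −20 °C). It adds in the anti, reagent-controlled sense to give the homopropargylic alcohol F5. Lindlar semi-hydrogenation (H2, Pd/CaCO3/Pb, quinoline) of F5 gives the terminal alkene, and the route is rejoined at 12.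

Step 14 (one-pot desilylation, aldol and retro-Claisen). The risks are direct acyl transfer in 18 before ring closure (giving the acyclic ester), attack of O11 on C7, and the wrong C3 epimer. The fallback separates the two events and sets out from 17. With O5 and O11 still silylated, so that no acyl shift is possible, a magnesium-templated aldol (MgBr2·OEt2, i-Pr2NEt, CH2Cl2) closes the ring to the cyclised bis-silyl ketol F6, which is purified and its C3/C8 configuration checked. HF·pyridine then removes both silyl groups from F6, which rejoins the route at 19; 19 transfers its acyl group from C8 to O5 to give 20.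

**Further compounds**
F1 | step 7 | (S)-4-benzyl-3-[(3,5,6-trimethyl-4-oxo-4H-pyran-2-yl)acetyl]oxazolidin-2-one | O=C(Cc1oc(C)c(C)c(=O)c1C)N1[C@@H](Cc2ccccc2)COC1=O
F2 | step 7 | (S)-4-benzyl-3-[(S)-2-(3,5,6-trimethyl-4-oxo-4H-pyran-2-yl)propanoyl]oxazolidin-2-one | O=C([C@@H](C)c1oc(C)c(C)c(=O)c1C)N1[C@@H](Cc2ccccc2)COC1=O
F3 | step 7 | (R)-2-(1-hydroxypropan-2-yl)-3,5,6-trimethyl-4H-pyran-4-one | OC[C@@H](C)c1oc(C)c(C)c(=O)c1C
F4 | step 7 | (S)-2-(3,5,6-trimethyl-4-oxo-4H-pyran-2-yl)propanal | O=C[C@@H](C)c1oc(C)c(C)c(=O)c1C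
F5 | step 9 | 2-[(2R,3S,4S,5S,6S)-5-hydroxy-4,6-dimethyl-3-(triethylsilyloxy)oct-7-yn-2-yl]-3,5,6-trimethyl-4H-pyran-4-one | C#C[C@H](C)[C@H](O)[C@H](C)[C@H](O[Si](CC)(CC)CC)[C@@H](C)c1oc(C)c(C)c(=O)c1C
F6 | step 14 | (2S,3R,4R,5R,6R)-5-(tert-butyldimethylsilyloxy)-3-ethyl-3-hydroxy-2,4,6-trimethyl-2-[(2R,3R,4S,6S)-3-(tert-butyldimethylsilyloxy)-2,4-dimethyl-5-oxo-6-(3,5,6-trimethyl-4-oxo-4H-pyran-2-yl)heptanoyl]cyclohexan-1-one | CC[C@@]1(O)[C@H](C)[C@@H](O[Si](C)(C)C(C)(C)C)[C@@H](C)C(=O)[C@@]1(C)C(=O)[C@H](C)[C@H](O[Si](C)(C)C(C)(C)C)[C@H](C)C(=O)[C@@H](C)c2oc(C)c(C)c(=O)c2C
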